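**Plan**
- Retrosynthesis: with seven benzyl ethers and a tert-butyl ester on C3 in place, the O1–C2 bond of ring C is cut (retro-oxa-Michael) to an alkylidene β-keto ester. Its C2=C3 bond is cut (Knoevenagel) into a ring B aldehyde and a ring A β-keto ester. The C5'–C8'' biaryl bond (Suzuki–Miyaura) and the C3–C4 bond (Claisen) are cut last.
- Forward: apigenin supplies the flavone rings intact. The biaryl is joined first, then the C2–C3 link, and ring C is closed last, followed by decarboxylation and hydrogenolysis.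
- Enabling feature: C2 sits on the O1–C2 bond, β to the C4 ketone of ring C. This bond opens and closes through the chalcone, and an ester on C3 turns the open form into a doubly activated acceptor that closes at low temperature.
- Stereochemistry: the only stereocentre, C2 (S), is set by a cinchona-derived bifunctional thiourea during that closure. The C3 centre formed with it is erased by acid-mediated decarboxylation, under which ring C does not reopen.

Key step: step 10

Assumption 1: the C5'–C8'' axis carries three small oxygen ortho substituents and is taken to rotate freely on the laboratory time scale, so no atropisomers need to be controlled.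
Assumption 2: the route is written for whichever thiourea pseudoenantiomer directs O1 to the face of C2 that gives the (2S) product. The sense would be checked on 17.

**Route**

Step 1
Reactants: 1 apigenin
Product: 2 5,7-bis(benzyloxy)-2-[4-(benzyloxy)phenyl]-4H-chromen-4-one (tri-O-benzylapigenin)
Conditions: BnBr (4.5 equiv), K2CO3, n-Bu4NI (cat.), DMF, 80 °C
Reagents that add atoms: benzyl bromide, BrCc1ccccc1
Why: Williamson etherification of all three phenols, in which the chelated 5-OH reacts last and is driven by the excess halide, the polar solvent and heat.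

Step 2
Reactants: 2 tri-O-benzylapigenin
Product: 3 5,7-bis(benzyloxy)-2-[4-(benzyloxy)phenyl]-8-iodo-4H-chromen-4-one
Conditions: NIS (1.05 equiv), TFA (cat.), MeCN/CH2Cl2, 0 °C to rt
Reagents that add atoms: N-iodosuccinimide, O=C1CCC(=O)N1I
Why: Electrophilic aromatic iodination, which in 5,7-dialkoxyflavones should go to C8 because C6 is flanked by two benzyloxy groups and the 4-alkoxyphenyl ring is deactivated by the pyranone.

Step 3
Reactants: 4 5-iodovanillin
Product: 5 3,4-dihydroxy-5-iodobenzaldehyde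
Conditions: BBr3, CH2Cl2, −78 °C to rt; then H2O
Reagents that add atoms: none
Why: Lewis-acid cleavage of the aryl methyl ether (BBr3 demethylation), which leaves the aldehyde and the aryl iodide untouched.

Step 4
Reactants: 5 3,4-dihydroxy-5-iodobenzaldehyde
Product: 6 3,4-bis(benzyloxy)-5-iodobenzaldehyde
Conditions: BnBr (2.3 equiv), K2CO3, DMF, rt to 50 °C
Reagents that add atoms: benzyl bromide, BrCc1ccccc1
Why: Williamson etherification of both catechol oxygens, which are unhindered and acidic.

Step 5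
Reactants: 6 3,4-bis(benzyloxy)-5-iodobenzaldehyde
Product: 7 3,4-bis(benzyloxy)-5-(4,4,5,5-tetramethyl-1,3,2-dioxaborolan-2-yl)benzaldehyde
Conditions: B2pin2, PdCl2(dppf) (5 mol%), KOAc, 1,4-dioxane, 85 °C
Reagents that add atoms: bis(pinacolato)diboron, CC1(C)OB(OC1(C)C)B1OC(C)(C)C(C)(C)O1
Why: Miyaura borylation of the aryl iodide, in which the weak acetate base suppresses coupling of the product with unreacted iodide and the aldehyde is tolerated.

Step 6
Reactants: 3 8-iodo-tri-O-benzylapigenin; 7 aryl pinacol boronate aldehyde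
Product: 8 3,4-bis(benzyloxy)-5-{5,7-bis(benzyloxy)-2-[4-(benzyloxy)phenyl]-4-oxo-4H-chromen-8-yl}benzaldehyde
Conditions: Pd(OAc)2 (5 mol%), SPhos (10 mol%), K3PO4, toluene/H2O, 90 °C
Reagents that add atoms: none
Why: Suzuki–Miyaura coupling in which boron sits on the less hindered, less electron-rich ring to limit protodeboronation and the bulky biaryl phosphine supports reductive elimination to the tri-ortho-substituted biaryl.

Step 7
Reactants: 9 methyl 2,4,6-trihydroxybenzoate
Product: 10 methyl 2,4-bis(benzyloxy)-6-hydroxybenzoate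
Conditions: BnBr (2.1 equiv), K2CO3, acetone, reflux
Reagents that add atoms: benzyl bromide, BrCc1ccccc1
Why: Williamson etherification that should stop at the bis-ether because the last phenol is hydrogen-bonded to the ester carbonyl and much less nucleophilic.

Step 8
Reactants: 10 methyl 2,4-bis(benzyloxy)-6-hydroxybenzoate; 11 tert-butyl acetate
Product: 13 tert-butyl 3-[2,4-bis(benzyloxy)-6-hydroxyphenyl]-3-oxopropanoate, via tert-butyl acetate lithium enolate 12 (not isolated)
Conditions: LDA (4.2 equiv), 11 (4 equiv), THF, −78 °C; then 10, −78 to 0 °C; aq. NH4Cl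
Reagents that add atoms: none
Why: Crossed Claisen condensation in which the excess of enolate 12 covers the phenoxide and the acidic product, and the tert-butyl ester resists lactonisation to a 4-hydroxycoumarin.

Step 9
Reactants: 8 biaryl aldehyde; 13 ring A β-keto ester
Product: 14 tert-butyl 2-[2,4-bis(benzyloxy)-6-hydroxybenzoyl]-3-(3,4-bis(benzyloxy)-5-{5,7-bis(benzyloxy)-2-[4-(benzyloxy)phenyl]-4-oxo-4H-chromen-8-yl}phenyl)prop-2-enoate, E and Z mixture
Conditions: piperidine (20 mol%), AcOH (20 mol%), 4 Å MS, toluene, rt; chromatography to remove any cyclised material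
Reagents that add atoms: none
Why: Knoevenagel condensation of the non-enolisable aryl aldehyde with the active methylene, run at room temperature and stopped early so that amine-promoted racemic ring closure stays minor.

Step 10
Reactants: 14 alkylidene β-keto ester (E and Z mixture)
Product: 15 tert-butyl (2S)-5,7-bis(benzyloxy)-2-(3,4-bis(benzyloxy)-5-{5,7-bis(benzyloxy)-2-[4-(benzyloxy)phenyl]-4-oxo-4H-chromen-8-yl}phenyl)-4-oxochromane-3-carboxylate (C3 epimers and enol form)
Conditions: 1-[3,5-bis(trifluoromethyl)phenyl]-3-(9-deoxy-epi-quinin-9-yl or 9-deoxy-epi-quinidin-9-yl)thiourea (10 mol%, the pseudoenantiomer that gives 2S), toluene, −25 °C; crude product taken on directly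
Reagents that add atoms: none
Why: The quinuclidine nitrogen takes the proton of the single free ring A phenol while the thiourea NH pair binds the two carbonyl oxygens of the alkylidene β-keto ester, and O1 then adds to the benzylidene carbon C2 to give a catalyst-bound enolate that is protonated at C3. The closest known reaction is the cinchona-thiourea-catalysed asymmetric intramolecular oxa-Michael addition of 2-hydroxyaryl alkylidene β-keto esters to flavanone-3-carboxylates. Ring C closes in a 6-endo-trig mode, forming the O1–C2 bond. The configuration at C2 is controlled by the catalyst through this two-point binding, which exposes one face of the C2=C3 bond to O1; the E and Z isomers interconvert under the amine by reversible conjugate addition and drain through the faster matched pathway. C3 arises as a labile mixture that is deleted in step 11. The step needs facial selectivity at C2 and attack by O1 only, which is secured because all other phenols are benzylated and because the C3 ester allows closure at −25 °C, where the retro-addition that would scramble C2 is slow.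

Step 11
Reactants: 15 tert-butyl (2S)-flavanone-3-carboxylate
Product: 17 (2S)-5,7-bis(benzyloxy)-2-(3,4-bis(benzyloxy)-5-{5,7-bis(benzyloxy)-2-[4-(benzyloxy)phenyl]-4-oxo-4H-chromen-8-yl}phenyl)chroman-4-one, via flavanone-3-carboxylic acid 16 (not isolated)
Conditions: TsOH·H2O (0.3 equiv), toluene, 80 °C
Reagents that add atoms: none
Why: Acid-mediated loss of 2-methylpropene from the tert-butyl ester and decarboxylation of the β-keto acid through its enol, which removes C3 as a stereocentre without the enolate that would open the O1–C2 bond, while benzyl ethers are stable to these conditions.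

Step 12
Reactants: 17 hepta-O-benzyl (2S)-flavanone
Product: 18 (2S)-2-{3,4-dihydroxy-5-[5,7-dihydroxy-2-(4-hydroxyphenyl)-4-oxo-4H-chromen-8-yl]phenyl}-5,7-dihydroxychroman-4-one (target)
Conditions: H2 (1 atm), 10% Pd/C, THF/MeOH, rt; stopped when the last benzyl ether is consumed
Reagents that add atoms: none
Why: Catalytic hydrogenolysis of the seven aryl benzyl ethers under neutral conditions, which should be faster than reduction of the flavone C2=C3 bond or the flavanone carbonyl and leaves C2 untouched.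

**Compound list**

1 | apigenin | O=c1cc(-c2ccc(O)cc2)oc2cc(O)cc(O)c12 | starting material
2 | 5,7-bis(benzyloxy)-2-[4-(benzyloxy)phenyl]-4H-chromen-4-one | O=c1cc(-c2ccc(OCc3ccccc3)cc2)oc2cc(OCc3ccccc3)cc(OCc3ccccc3)c12 | intermediate
3 | 5,7-bis(benzyloxy)-2-[4-(benzyloxy)phenyl]-8-iodo-4H-chromen-4-one | O=c1cc(-c2ccc(OCc3ccccc3)cc2)oc2c(I)c(OCc3ccccc3)cc(OCc3ccccc3)c12 | intermediate
4 | 5-iodovanillin | COc1cc(C=O)cc(I)c1O | starting material
5 | 3,4-dihydroxy-5-iodobenzaldehyde | O=Cc1cc(O)c(O)c(I)c1 | intermediate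
6 | 3,4-bis(benzyloxy)-5-iodobenzaldehyde | O=Cc1cc(OCc2ccccc2)c(OCc2ccccc2)c(I)c1 | intermediate
7 | 3,4-bis(benzyloxy)-5-(4,4,5,5-tetramethyl-1,3,2-dioxaborolan-2-yl)benzaldehyde | O=Cc1cc(OCc2ccccc2)c(OCc2ccccc2)c(B2OC(C)(C)C(C)(C)O2)c1 | intermediate
8 | 3,4-bis(benzyloxy)-5-{5,7-bis(benzyloxy)-2-[4-(benzyloxy)phenyl]-4-oxo-4H-chromen-8-yl}benzaldehyde | O=Cc1cc(OCc2ccccc2)c(OCc2ccccc2)c(-c2c(OCc3ccccc3)cc(OCc3ccccc3)c3c(=O)cc(-c4ccc(OCc5ccccc5)cc4)oc23)c1 | intermediate
9 | methyl 2,4,6-trihydroxybenzoate | COC(=O)c1c(O)cc(O)cc1O | starting material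
10 | methyl 2,4-bis(benzyloxy)-6-hydroxybenzoate | COC(=O)c1c(O)cc(OCc2ccccc2)cc1OCc3ccccc3 | intermediate
11 | tert-butyl acetate | CC(=O)OC(C)(C)C | starting material
12 | lithium enolate of tert-butyl acetate (formed in the flask) | [Li+].[O-]C(=C)OC(C)(C)C | intermediate
13 | tert-butyl 3-[2,4-bis(benzyloxy)-6-hydroxyphenyl]-3-oxopropanoate | CC(C)(C)OC(=O)CC(=O)c1c(O)cc(OCc2ccccc2)cc1OCc3ccccc3 | intermediate
14 | alkylidene β-keto ester, E and Z mixture (name as in step 9) | CC(C)(C)OC(=O)C(=Cc1cc(OCc2ccccc2)c(OCc2ccccc2)c(-c2c(OCc3ccccc3)cc(OCc3ccccc3)c3c(=O)cc(-c4ccc(OCc5ccccc5)cc4)oc23)c1)C(=O)c1c(O)cc(OCc2ccccc2)cc1OCc3ccccc3 | intermediate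
15 | tert-butyl (2S)-hepta-O-benzyl-flavanone-3-carboxylate, C3 unassigned (name as in step 10) | O=C1C(C(=O)OC(C)(C)C)[C@@H](c2cc(OCc3ccccc3)c(OCc3ccccc3)c(-c3c(OCc4ccccc4)cc(OCc4ccccc4)c4c(=O)cc(-c5ccc(OCc6ccccc6)cc5)oc34)c2)Oc2cc(OCc3ccccc3)cc(OCc3ccccc3)c21 | intermediate
16 | (2S)-hepta-O-benzyl-flavanone-3-carboxylic acid, C3 unassigned (formed in the flask) | O=C1C(C(=O)O)[C@@H](c2cc(OCc3ccccc3)c(OCc3ccccc3)c(-c3c(OCc4ccccc4)cc(OCc4ccccc4)c4c(=O)cc(-c5ccc(OCc6ccccc6)cc5)oc34)c2)Oc2cc(OCc3ccccc3)cc(OCc3ccccc3)c21 | intermediate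
17 | (2S)-5,7-bis(benzyloxy)-2-(3,4-bis(benzyloxy)-5-{5,7-bis(benzyloxy)-2-[4-(benzyloxy)phenyl]-4-oxo-4H-chromen-8-yl}phenyl)chroman-4-one | O=C1C[C@@H](c2cc(OCc3ccccc3)c(OCc3ccccc3)c(-c3c(OCc4ccccc4)cc(OCc4ccccc4)c4c(=O)cc(-c5ccc(OCc6ccccc6)cc5)oc34)c2)Oc2cc(OCc3ccccc3)cc(OCc3ccccc3)c21 | intermediate
18 | (2S)-2-{3,4-dihydroxy-5-[5,7-dihydroxy-2-(4-hydroxyphenyl)-4-oxo-4H-chromen-8-yl]phenyl}-5,7-dihydroxychroman-4-one (CNP0204144.1) | O=C1C[C@@H](c2cc(O)c(O)c(-c3c(O)cc(O)c4c(=O)cc(-c5ccc(O)cc5)oc34)c2)Oc2cc(O)cc(O)c21 | target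

**Step count and risks**

Total steps: 12. Longest linear sequence: 8 steps (steps 3, 4, 5, 6, 9, 10, 11, 12, from 5-iodovanillin).

Steps most likely to fail:

1. Step 10. Facial selectivity at C2 may be eroded by uncatalysed or residual-amine-promoted ring closure, by poor fit of the large biaryl substrate to the catalyst, or by retro-addition during handling. Fallback, setting out from 8 and returning at 17: Claisen–Schmidt condensation of 8 with 1-[2,4-bis(benzyloxy)-6-hydroxyphenyl]ethanone (KOH, EtOH/THF, rt) should give the 2'-hydroxychalcone F1. NaOAc in refluxing EtOH should close it to the racemic hepta-O-benzyl flavanone F2. Kinetic resolution by asymmetric transfer hydrogenation ([Cp*RhCl2]2 with the TsDPEN enantiomer matched to the (2R) ketone, HCO2H/Et3N, EtOAc, rt) should reduce the unwanted enantiomer to the cis-(2R,4R)-flavan-4-ol F3, which is separated, and leave (2S)-flavanone 17 for step 12.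

2. Step 6. Protodeboronation of the ortho-alkoxy boronate and slow reductive elimination to the tri-ortho-substituted biaryl may let reduction of the hindered iodoflavone take over. Fallback, setting out from 6 and returning at 8: stannylation of 6 with hexamethylditin (Pd(PPh3)4, toluene, 100 °C) should give 3,4-bis(benzyloxy)-5-(trimethylstannyl)benzaldehyde F4. Stille coupling of this stannane with iodide 3 (Pd(PPh3)4, CuI, CsF, DMF, 60 °C) avoids aqueous base and should deliver 8.

3. Step 8. The ester, held as a chelated phenoxide and flanked by two ortho oxygens, may resist enolate addition, or the product may lactonise to a 4-hydroxycoumarin on warming. Fallback, setting out from 10 and returning at 13: benzylation of the remaining phenol (BnBr, K2CO3, DMF, 80 °C) should give methyl 2,4,6-tris(benzyloxy)benzoate F5. Claisen condensation with enolate 12 (THF, −78 to 0 °C) should give tert-butyl 3-oxo-3-[2,4,6-tris(benzyloxy)phenyl]propanoate F6. Chelation-controlled removal of one ortho benzyl ether with MgBr2·OEt2 (toluene/Et2O, 60 °C) should then give 13.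

Further compounds
F1 | step 10 | (E)-1-[2,4-bis(benzyloxy)-6-hydroxyphenyl]-3-(3,4-bis(benzyloxy)-5-{5,7-bis(benzyloxy)-2-[4-(benzyloxy)phenyl]-4-oxo-4H-chromen-8-yl}phenyl)prop-2-en-1-one | O=C(/C=C/c1cc(OCc2ccccc2)c(OCc2ccccc2)c(-c2c(OCc3ccccc3)cc(OCc3ccccc3)c3c(=O)cc(-c4ccc(OCc5ccccc5)cc4)oc23)c1)c1c(O)cc(OCc2ccccc2)cc1OCc3ccccc3
F2 | step 10 | racemic 5,7-bis(benzyloxy)-2-(3,4-bis(benzyloxy)-5-{5,7-bis(benzyloxy)-2-[4-(benzyloxy)phenyl]-4-oxo-4H-chromen-8-yl}phenyl)chroman-4-one | O=C1CC(c2cc(OCc3ccccc3)c(OCc3ccccc3)c(-c3c(OCc4ccccc4)cc(OCc4ccccc4)c4c(=O)cc(-c5ccc(OCc6ccccc6)cc5)oc34)c2)Oc2cc(OCc3ccccc3)cc(OCc3ccccc3)c21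
F3 | step 10 | (2R,4R)-hepta-O-benzyl-cis-flavan-4-ol, 8-{2,3-bis(benzyloxy)-5-[(2R,4R)-5,7-bis(benzyloxy)-4-hydroxychroman-2-yl]phenyl}-5,7-bis(benzyloxy)-2-[4-(benzyloxy)phenyl]-4H-chromen-4-one | O[C@@H]1C[C@H](c2cc(OCc3ccccc3)c(OCc3ccccc3)c(-c3c(OCc4ccccc4)cc(OCc4ccccc4)c4c(=O)cc(-c5ccc(OCc6ccccc6)cc5)oc34)c2)Oc2cc(OCc3ccccc3)cc(OCc3ccccc3)c21
F4 | step 6 | 3,4-bis(benzyloxy)-5-(trimethylstannyl)benzaldehyde | O=Cc1cc(OCc2ccccc2)c(OCc2ccccc2)c([Sn](C)(C)C)c1
F5 | step 8 | methyl 2,4,6-tris(benzyloxy)benzoate | COC(=O)c1c(OCc2ccccc2)cc(OCc2ccccc2)cc1OCc3ccccc3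
F6 | step 8 | tert-butyl 3-oxo-3-[2,4,6-tris(benzyloxy)phenyl]propanoate | CC(C)(C)OC(=O)CC(=O)c1c(OCc2ccccc2)cc(OCc2ccccc2)cc1OCc3ccccc3
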